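The data stem from a simulated flask on assumed constants; the scatter is artificial.

If you want a figure for flask epsilon that you can check by hand against the readings, count in powers of ten.

| setting | teal | green | gamma | epsilon |
|---|---|---|---|---|
| starting material | 0.14 M | 0.32 M | 0.21 M | 0.21 M |
| gas | 23 mM (held) | 23 mM (held) | 23 mM (held) | 23 mM (held) |
| remark | run made earlier | run made earlier |  |  |
| time |  |  | 20 h | 40 h |

| run | time / h | side product A / % | intermediate C / % | intermediate A / % | target / % | starting material / % | intermediate B / % |
|---|---|---|---|---|---|---|---|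
| teal | 1.50 | 0 | 0.6 | 1.5 | 0 | 86.6 | 10.2 |
| teal | 3.00 | 0 | 1.0 | 4.1 | 0.3 | 77.7 | 19.3 |
| teal | 6.00 | 3.0 | 2.0 | 10.1 | 0 | 54.6 | 31.5 |
| teal | 10.0 | 5.7 | 3.6 | 14.0 | 0 | 33.4 | 41.9 |
| teal | 20.0 | 10.1 | 7.5 | 14.8 | 2.4 | 11.0 | 52.0 |
| green | 1.50 | 0 | 0 | 1.4 | 0.4 | 88.2 | 11.0 |
| green | 3.00 | 1.1 | 0 | 2.3 | 0 | 77.7 | 18.8 |
| green | 6.00 | 2.9 | 0.6 | 5.8 | 0.7 | 58.0 | 32.2 |
| green | 10.0 | 4.1 | 2.1 | 9.2 | 0.3 | 39.0 | 44.3 |
| green | 20.0 | 6.4 | 8.0 | 12.4 | 2.0 | 12.9 | 51.3 |

(scatter of a reading: 1 percentage point)

- the numbers in the tables scatter with a standard deviation of 1 percentage point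
- at the start none of the gas is in solution

* which of these there is most of at the end, counted by the starting material in it, gamma (intermediate C / starting material / intermediate A / intermediate B / side product A)
* which of these there is most of at the end, counted by the starting material in it, epsilon (intermediate C / starting material / intermediate A / intermediate B / side product A)
* the largest of these amounts at the end, in percent of the starting material charged, gamma
* the largest of these amounts at the end, in percent of the starting material charged, epsilon

At 20.0 h the teal and green runs read 52.0% and 51.3% of intermediate B although their charges differ, so I expect about 51.6% in flask gamma, with 11.9% of starting material left. I take intermediate C and target as what has left intermediate B. Between 10.0 h and 20.0 h they gained 7 percentage points on average, while intermediate B stood near 47.4%. So: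

tenfold time = 2.3 × 47.4% × 10.0 h / 7 points = 157 h

This is the time in which an unfed first-order pool falls by one power of ten. The window from 20 h to 40 h is 0.128 of a power, a factor of 0.746.

I bracket epsilon with two extreme flasks. In the first, starting material stops feeding intermediate B at 20 h, and the pool of intermediate B drains. In the second, that pool stops draining, and the remaining starting material turns into intermediate B in the same share as so far, which adds 7.01%.

[intermediate B], low = 51.6% × 0.746 = 38.5%

[intermediate B], high = 51.6% + 7.01% = 58.7%

Starting material has a tenfold time of 21.7 h, shorter than 157 h, so the feed arrives early and drains too. My figure: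

(51.6% + 7.01%) × 0.746 = 43.7%

The low end stands above every other reading of the teal and green runs at 20.0 h, so I expect intermediate B to lead in gamma and in epsilon.

The forecast names intermediate B for gamma at 51.5% and intermediate B for epsilon at 39%, lower than my 43.7%: “B still leads over C and side product A.”

    starting material + reagent ⇌ intermediate A (K = 125 M⁻¹, k = 5.08 × 10⁻⁴ M⁻¹ s⁻¹)
    starting material → intermediate B (k = 1.96 × 10⁻⁵ s⁻¹)
    starting material + reagent → side product A (k = 2.04 × 10⁻⁴ M⁻¹ s⁻¹)
    intermediate A → side product B (k = 6.23 × 10⁻⁶ s⁻¹)
    intermediate B ⇌ intermediate C (K = 26.8, k = 3.51 × 10⁻⁶ s⁻¹)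
    intermediate C → target (k = 1.10 × 10⁻⁵ s⁻¹)
    gas ⇌ reagent, rate k7*(csat - [reagent]) (kL = 1.45 × 10⁻⁴ s⁻¹)

Intermediate B leads in gamma with 51.7% and in epsilon with 46.7%. Part of what holds it up in epsilon is the drag of gas crossing into reagent, together with the time given: with that drag taken away it stands at 39.6%, and left for 400 h at 0.599%. In the flask epsilon left until 4.0 d, the tenfold time of 157 h, carried on from 40 h, takes 46.7% down to 20.5% without feed, and that flask holds 25.2%.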